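In a one-step world the target would climb at one steady pace, but the larch run bends.

| flask | starting material | reagent in the second phase | remark | time | volume of the second phase over the first |
|---|---|---|---|---|---|
| alder | 0.12 M | 0.072 M | run made earlier |  |  |
| larch | 0.12 M | 0.29 M | run made earlier |  |  |
| maple | 0.060 M | 0.144 M | run made earlier |  |  |
| flask | 0.12 M | 0.144 M |  | 10 min | 0.25 |

| run | time / min | target / % |
|---|---|---|
| alder | 1.33 | 0.7 |
| alder | 4.00 | 3.9 |
| alder | 6.00 | 6.9 |
| alder | 10.0 | 10.7 |
| larch | 1.33 | 3.8 |
| larch | 4.00 | 13.1 |
| larch | 6.00 | 19.0 |
| larch | 10.0 | 20.7 |
| maple | 0.833 | 2.3 |
| maple | 2.00 | 3.5 |
| maple | 4.00 | 10.2 |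
| maple | 10.0 | 18.1 |

(each reading ± 1 percentage point)

- in the second phase: reagent in the second phase; everything else is in the first
- charges count per volume of the first phase; a concentration in a rate is the amount of a species over the volume of its own phase; every rate counts per litre of the first phase
- the numbers in the tables scatter with a standard deviation of 1 percentage point
- the earlier runs hold the two phases in the same ratio of volumes as the flask asked about

- Tuesday's: doubling the amount of reagent in the second phase, all else as stated
- Friday's: doubling the transfer coefficient of the reagent in the second phase, all else as stated

* target at 10 min, in percent of the starting material charged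
* the change that raises the amount of target at 10 min, in percent of the starting material charged most ("none" if none brings more than 2 percentage points) (Tuesday's / Friday's / none)
* amount of target at 10 min, in percent of the starting material charged, after Friday's

The larch run, at 0.29 M of reagent in the second phase, read 13.1% at 4.00 min, 19.0% at 6.00 min and 20.7% at 10.0 min. So it rose like a tank filling towards a level, and I took that last reading as the level. Its reading at 4.00 min then gives a time constant of 3.99 min. The alder run, charged with the same starting material but 0.072 M of reagent, read less at the same 10.0 min: 10.7%.

Suppose reagent, in proportion to its charge, speeds the making and the loss of target alike. Then their ratio, the selectivity factor, holds, the level stays, and the time constant goes inversely with the reagent charge. The flask's time constant towards that level is therefore 8.04 min: its filling time.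

The asked 10 min is 1.24 filling times, so I committed to 14.7%. On that supposition Tuesday's divided the filling time by 2, which gave me 19.0%, a gain of 4.3 percentage points. For Friday's I had no filling time.

The forecast said 16% for the flask, more than my figure, and 19% after Friday's, with Tuesday's ahead: “Tuesday's is the better bet”.

The flask gave 16.8%, 2 points above my reckoning. Tuesday's brought 3.9 points and Friday's 2 points, reaching 18.8%, so the better change was Tuesday's.

    reagent in the reaction phase + target → over-reacted product (k = 3.90 M⁻¹ min⁻¹)
    reagent in the reaction phase ⇌ reagent in the second phase, rate k2*([reagent in the reaction phase] - [reagent in the second phase]/K2) per volume of the first phase (partition coefficient = 15.0, kL = 0.280 min⁻¹)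
    starting material + reagent in the reaction phase → target (k = 2.20 M⁻¹ min⁻¹)
    reagent in the reaction phase + target → over-reaction product (k = 2.00 M⁻¹ min⁻¹)

The same flask stopped at 4.0 min is 0.498 filling times in, so the rise towards 20.7% gave me 8.11%. That neighbouring flask kept 91% of its starting material and held 7.85% of target.

The numbers in the tables are calculated from invented constants, noise included.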